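**Retrosynthetic overview**

1. The target comes from its O-silyl ether, and that from a bis-furan ketone. Both maleic anhydride rings (ring A and ring B) are unveiled together, last, by a one-pot twofold singlet-oxygen dearomatisation and lactol oxidation of two 3,4-disubstituted furans.
2. The bis-furan comes from a ring A bromide and a ring B 1,1-disubstituted alkene. A CuH/Pd asymmetric anti-Markovnikov hydroarylation forms the ring A–CH2 bond and sets the only stereocenter.
3. Both furans come from symmetric 3,4-dibromofuran by mono bromine–metal exchange: Br/Li, then CH2O/TBSCl for ring A; Br/Mg, zinc, Negishi coupling with 2-bromohept-1-ene, then Br/Li and epoxide opening for ring B.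
4. No ring is built de novo. The ketone is carried as the alcohol through the CuH step.

Assumptions: the target is taken as isolable in the drawn open hydroxymethyl–anhydride form, so the hydroxyl is freed last under anhydrous acid; in step 4 the ligand enantiomer is taken to be the one that a pilot run shows to give the (S) center; 1, 5 and 9 are bought.

**Route**

Step 1
Reactants: 1 3,4-dibromofuran
Product: 4 tert-butyl[(4-bromofuran-3-yl)methoxy]dimethylsilane, via 3-bromo-4-lithiofuran 2 (not isolated), via lithium (4-bromofuran-3-yl)methanolate 3 (not isolated)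
Conditions: n-BuLi (1.05 equiv), THF, −78 °C; CH2O (g); then TBSCl, DMAP (cat.), −78 °C → rt
Reagents that add atoms: formaldehyde C=O; tert-butyldimethylsilyl chloride CC(C)(C)[Si](C)(C)Cl
Why: Mono bromine–lithium exchange on the symmetric dibromide is clean at −78 °C, the aryllithium adds to monomeric formaldehyde, and the lithium alkoxide is silylated in the same flask (halogen–metal exchange, 1,2-addition, O-silylation).

Step 2
Reactants: 1 3,4-dibromofuran; 5 2-bromohept-1-ene
Product: 8 3-bromo-4-(hept-1-en-2-yl)furan, via (4-bromofuran-3-yl)magnesium chloride 6 (not isolated), via (4-bromofuran-3-yl)zinc chloride 7 (not isolated)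
Conditions: i-PrMgCl·LiCl (1.05 equiv), THF, 0 °C → rt; ZnCl2 (1.1 equiv, THF), 0 °C; then 5, Pd(PPh3)4 (3 mol %), THF, rt
Reagents that add atoms: none
Why: Bromine–magnesium exchange with the LiCl-activated isopropyl Grignard reagent stops after one bromine, since the neighbouring bromine accelerates the first exchange inductively and the arylmagnesium formed resists a second one. Transmetalation to zinc then sets up a Negishi coupling in which the alkenyl C–Br bond of 5 should add to zerovalent palladium much faster than the electron-rich 3-furyl C–Br bond, so the ring bromide survives.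

Step 3
Reactants: 8 3-bromo-4-(hept-1-en-2-yl)furan; 9 rac-2-butyloxirane
Product: 11 (2RS)-1-[4-(hept-1-en-2-yl)furan-3-yl]hexan-2-ol, via [4-(hept-1-en-2-yl)furan-3-yl]lithium 10 (not isolated)
Conditions: n-BuLi, THF, −78 °C; 9, BF3·OEt2, −78 °C; aq. NH4Cl
Reagents that add atoms: none
Why: Bromine–lithium exchange and Lewis-acid-promoted SN2 opening of the epoxide at its CH2 carbon install the six-carbon chain at the alcohol oxidation level. BF3 only activates the epoxide, so the reaction runs below the decomposition temperature of 3-lithiofurans, and the racemic carbinol center is erased in step 5.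

Step 4
Reactants: 4 tert-butyl[(4-bromofuran-3-yl)methoxy]dimethylsilane; 11 (2RS)-1-[4-(hept-1-en-2-yl)furan-3-yl]hexan-2-ol
Product: 13 (2RS)-1-{4-[(2S)-1-(4-{[tert-butyl(dimethyl)silyl]oxymethyl}furan-3-yl)heptan-2-yl]furan-3-yl}hexan-2-ol, via dimethoxy(methyl)silyl ether of the coupled alcohol 12 (not isolated)
Conditions: Cu(OAc)2 (5 mol %), DTBM-SEGPHOS (5.5 mol %; enantiomer chosen for the (S) product), [PdCl(η3-PhC3H4)]2 (2 mol %), BrettPhos (4.4 mol %), NaOSiMe3 (2 equiv), MeSiH(OMe)2 (5 equiv), THF, 45 °C; then K2CO3 (cat.), MeOH, rt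
Reagents that add atoms: none
Why: In this dual CuH/Pd asymmetric anti-Markovnikov hydroarylation of a 1,1-disubstituted alkene, the ligand-bound CuH places Cu on the terminal CH2 and H on the carbon bearing ring B and pentyl, which sets the (S) center under ligand control. The primary alkylcopper then transmetalates to the aryl–Pd–Br from 4 and reductive elimination forms the ring A–CH2 bond. The free hydroxyl is silylated in situ and released by methanolysis, whereas a ketone would be reduced by CuH.

Step 5
Reactants: 13 (2RS)-1-{4-[(2S)-1-(4-{[tert-butyl(dimethyl)silyl]oxymethyl}furan-3-yl)heptan-2-yl]furan-3-yl}hexan-2-ol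
Product: 14 1-{4-[(2S)-1-(4-{[tert-butyl(dimethyl)silyl]oxymethyl}furan-3-yl)heptan-2-yl]furan-3-yl}hexan-2-one
Conditions: Dess–Martin periodinane, pyridine, CH2Cl2, 0 °C → rt
Reagents that add atoms: none
Why: Buffered Dess–Martin oxidation of the secondary alcohol leaves both furans, the silyl ether and the stereocenter untouched, and removes the hydroxyl that would otherwise trap the ring B endoperoxide as a cyclic acetal in step 6.

Step 6 (key step)
Reactants: 14 1-{4-[(2S)-1-(4-{[tert-butyl(dimethyl)silyl]oxymethyl}furan-3-yl)heptan-2-yl]furan-3-yl}hexan-2-one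
Product: 17 3-{[tert-butyl(dimethyl)silyl]oxymethyl}-4-{(2S)-2-[2,5-dioxo-4-(2-oxohexyl)-2,5-dihydrofuran-3-yl]heptyl}furan-2,5-dione, via bis-endoperoxide 15 (not isolated), via bis(γ-hydroxybutenolide) 16 (not isolated)
Conditions: O2, hν (visible), tetraphenylporphyrin (cat.), i-Pr2NEt, CH2Cl2, −78 → 0 °C; filter through SiO2; then pyridinium chlorochromate [C5H5NH][CrO3Cl], 4 Å MS, CH2Cl2, rt
Reagents that add atoms: dioxygen O=O
Why: Each 3,4-disubstituted furan undergoes [4+2] cycloaddition with singlet oxygen across C2/C5 (dearomatisation), and amine-induced Kornblum–DeLaMare rearrangement gives γ-hydroxybutenolides whose regio- and stereoisomers all converge. Chlorochromate oxidation of the two lactols then closes both maleic anhydrides at once; the stereocenter is not involved and sees only a hindered amine at low temperature.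

Step 7
Reactants: 17 3-{[tert-butyl(dimethyl)silyl]oxymethyl}-4-{(2S)-2-[2,5-dioxo-4-(2-oxohexyl)-2,5-dihydrofuran-3-yl]heptyl}furan-2,5-dione
Product: 18 3-(hydroxymethyl)-4-{(2S)-2-[2,5-dioxo-4-(2-oxohexyl)-2,5-dihydrofuran-3-yl]heptyl}furan-2,5-dione (CNP0537712.1)
Conditions: HF·pyridine, MeCN, 0 °C (dilute); cold acidic work-up
Reagents that add atoms: none
Why: Fluoride cleavage of the primary silyl ether under acidic, non-hydrolytic conditions keeps both anhydrides closed, because pyridine stays protonated and cannot catalyse acylation of the freed alcohol, and it cannot epimerise the γ-stereocenter.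

**Compound list**

1 | 3,4-dibromofuran | Brc1cocc1Br | starting material
2 | 3-bromo-4-lithiofuran | [Li]c1cocc1Br | intermediate
3 | lithium (4-bromofuran-3-yl)methanolate | [Li+].[O-]Cc1cocc1Br | intermediate
4 | tert-butyl[(4-bromofuran-3-yl)methoxy]dimethylsilane | CC(C)(C)[Si](C)(C)OCc1cocc1Br | intermediate
5 | 2-bromohept-1-ene | CCCCCC(Br)=C | starting material
6 | (4-bromofuran-3-yl)magnesium chloride | Cl[Mg]c1cocc1Br | intermediate
7 | (4-bromofuran-3-yl)zinc chloride | Cl[Zn]c1cocc1Br | intermediate
8 | 3-bromo-4-(hept-1-en-2-yl)furan | CCCCCC(=C)c1cocc1Br | intermediate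
9 | rac-2-butyloxirane (1,2-epoxyhexane) | CCCCC1CO1 | starting material
10 | [4-(hept-1-en-2-yl)furan-3-yl]lithium | [Li]c1cocc1C(=C)CCCCC | intermediate
11 | (2RS)-1-[4-(hept-1-en-2-yl)furan-3-yl]hexan-2-ol (racemic) | CCCCCC(=C)c1cocc1CC(O)CCCC | intermediate
12 | dimethoxy(methyl)silyl ether of 13 (S at the heptane C2; carbinol epimers) | CCCCC[C@@H](Cc1cocc1CO[Si](C)(C)C(C)(C)C)c1cocc1CC(O[Si](C)(OC)OC)CCCC | intermediate
13 | (2RS)-1-{4-[(2S)-1-(4-{[tert-butyl(dimethyl)silyl]oxymethyl}furan-3-yl)heptan-2-yl]furan-3-yl}hexan-2-ol (1:1 carbinol epimers) | CCCCC[C@@H](Cc1cocc1CO[Si](C)(C)C(C)(C)C)c1cocc1CC(O)CCCC | intermediate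
14 | 1-{4-[(2S)-1-(4-{[tert-butyl(dimethyl)silyl]oxymethyl}furan-3-yl)heptan-2-yl]furan-3-yl}hexan-2-one | CCCCC[C@@H](Cc1cocc1CO[Si](C)(C)C(C)(C)C)c1cocc1CC(=O)CCCC | intermediate
15 | bis-endoperoxide of 14 (each furan as a 2,3,7-trioxabicyclo[2.2.1]hept-5-ene; S at the side-chain center; bridgehead diastereomers) | CCCCC[C@@H](CC1=C(CO[Si](C)(C)C(C)(C)C)C2OOC1O2)C1=C(CC(=O)CCCC)C2OOC1O2 | intermediate
16 | bis(5-hydroxy-2(5H)-furanone) from 15 (S at the side-chain center; lactol regio- and stereoisomer mixture, one regioisomer drawn) | CCCCC[C@@H](CC1=C(CO[Si](C)(C)C(C)(C)C)C(O)OC1=O)C1=C(CC(=O)CCCC)C(O)OC1=O | intermediate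
17 | 3-{[tert-butyl(dimethyl)silyl]oxymethyl}-4-{(2S)-2-[2,5-dioxo-4-(2-oxohexyl)-2,5-dihydrofuran-3-yl]heptyl}furan-2,5-dione | CCCCC[C@@H](CC1=C(CO[Si](C)(C)C(C)(C)C)C(=O)OC1=O)C1=C(CC(=O)CCCC)C(=O)OC1=O | intermediate
18 | 3-(hydroxymethyl)-4-{(2S)-2-[2,5-dioxo-4-(2-oxohexyl)-2,5-dihydrofuran-3-yl]heptyl}furan-2,5-dione | CCCCC[C@@H](CC1=C(CO)C(=O)OC1=O)C1=C(CC(=O)CCCC)C(=O)OC1=O | target

**Step count and risks**

Total: 7 steps. Longest linear sequence: 6 steps (1 → 8 → 11 → 13 → 14 → 17 → 18); bromide 4 is one step off this line.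

Most likely to fail:

- **Step 4 (stereo-defining hydroarylation).** Both partners are ortho-substituted furans, a substrate class not yet shown for this reaction, so rate and ee are uncertain. The fallback sets out from 11 and separates the stereo-setting event from the C–C coupling. Copper-catalysed enantioselective protoboration of the 1,1-disubstituted alkene (CuCl, chiral imidazolinium-derived carbene ligand, NaOt-Bu, B2pin2, MeOH, THF, −50 °C → rt) puts boron on the terminal carbon and a proton on the carbon bearing ring B. This gives (2RS)-1-{4-[(2R)-1-(4,4,5,5-tetramethyl-1,3,2-dioxaborolan-2-yl)heptan-2-yl]furan-3-yl}hexan-2-ol F3, which has the same spatial arrangement as 13; the descriptor is R only because CH2B ranks below pentyl. Its ee can be measured and upgraded. A B-alkyl Suzuki–Miyaura coupling with bromide 4 (Pd(OAc)2, RuPhos, K3PO4, toluene/H2O, 80 °C) then comes back to the route at 13.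

- **Step 6 (twofold furan-to-anhydride oxidation).** Two endoperoxides, an acidic keto-methylene and a base-sensitive product meet in one flask. The fallback sets out from 14 and replaces the cycloaddition by electrophilic oxidation to the acetal level. Anodic 2,5-dimethoxylation of both furans (constant current, MeOH, Et4NOTs, carbon electrodes, −10 °C) gives the bis(2,5-dimethoxy-2,5-dihydrofuran) F4. Mild hydrolysis (PPTS, acetone/H2O, 0 °C, short contact to spare the silyl ether) opens it to the bis[(Z)-enedial] F5. Chlorite oxidation (NaClO2, NaH2PO4, 2-methylbut-2-ene, t-BuOH/H2O) gives the bis(maleic acid) F6. Careful acidification and concentration from toluene cyclodehydrate F6, and the route is rejoined at 17.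

- **Step 2 (exchange and chemoselective Negishi coupling).** Arylzinc 7 also carries a C–Br bond and could oligomerise under palladium catalysis. The fallback sets out from Grignard reagent 6, formed from 1 exactly as in step 2, and avoids zinc and palladium. Reagent 6 is added to N-methoxy-N-methylhexanamide (THF, 0 °C) to give the chloromagnesium hemiaminal chelate F1. On NH4Cl work-up this collapses to 1-(4-bromofuran-3-yl)hexan-1-one F2. Wittig methylenation (Ph3PCH3Br, KOt-Bu, THF, 0 °C) then returns to the route at 8.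

**Further compounds**

F1 | step 2 | chloromagnesium 1-(4-bromofuran-3-yl)-1-[methoxy(methyl)amino]hexan-1-olate | CCCCCC(O[Mg]Cl)(N(C)OC)c1cocc1Br
F2 | step 2 | 1-(4-bromofuran-3-yl)hexan-1-one | CCCCCC(=O)c1cocc1Br
F3 | step 4 | (2RS)-1-{4-[(2R)-1-(4,4,5,5-tetramethyl-1,3,2-dioxaborolan-2-yl)heptan-2-yl]furan-3-yl}hexan-2-ol | CCCCC[C@@H](CB1OC(C)(C)C(C)(C)O1)c1cocc1CC(O)CCCC
F4 | step 6 | 1-{4-[(2S)-1-(4-{[tert-butyl(dimethyl)silyl]oxymethyl}-2,5-dimethoxy-2,5-dihydrofuran-3-yl)heptan-2-yl]-2,5-dimethoxy-2,5-dihydrofuran-3-yl}hexan-2-one (acetal diastereomers) | CCCCC[C@@H](CC1=C(CO[Si](C)(C)C(C)(C)C)C(OC)OC1OC)C1=C(CC(=O)CCCC)C(OC)OC1OC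
F5 | step 6 | bis[(Z)-but-2-enedial] from F4 (S at the side-chain center) | CCCCC[C@@H](C/C(C=O)=C(\CO[Si](C)(C)C(C)(C)C)C=O)/C(C=O)=C(\CC(=O)CCCC)C=O
F6 | step 6 | bis[(Z)-but-2-enedioic acid] from F5 (S at the side-chain center) | CCCCC[C@@H](C/C(C(=O)O)=C(\CO[Si](C)(C)C(C)(C)C)C(=O)O)/C(C(=O)O)=C(\CC(=O)CCCC)C(=O)O
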